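**Retrosynthetic overview**

- The 7-O-sulfate goes on last, onto the one free phenol of 6-hydroxyluteolin 5,6,3',4'-tetraacetate (peracetylation, then selective 7-O-deacetylation); ammonolysis then frees the other four hydroxyls.
- 6-Hydroxyluteolin comes from 5,6,7-trimethoxy-3',4'-diacetoxyflavone by BBr3.
- Key disconnection is O1–C8a of ring C. C8a is the only hydrogen-bearing ortho carbon of the 2,3,4-trimethoxybenzoyl ring (ring A) and lies para to the C6 oxygen, so the ring C ether is made from that C–H bond and the enol O–H of an open-chain 1,3-diketone by anodic dehydrogenative coupling.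
- The diketone is cut at C2–C3: C-acylation of 2,3,4-trimethoxyacetophenone with 3,4-diacetoxybenzoyl chloride. Rings A and B are bought; ring C is the only ring formed.

Key step: step 4

Assumption: the target is taken as the free aryl hydrogen sulfate as drawn, so the last step ends with one equivalent of mineral acid; the free acid is expected to be acid-labile and is best kept cold.

**Route**

Step 1
Reactants: 1 3,4-dihydroxybenzoic acid
Product: 2 3,4-diacetoxybenzoic acid
Conditions: Ac2O (2.5 equiv), pyridine, cat. DMAP, 0 °C → rt; then H2O, cold 1 M HCl work-up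
Reagents that add atoms: acetic anhydride, CC(=O)OC(C)=O
Why: DMAP-catalysed O-acetylation (nucleophilic acyl substitution) of both phenols; any mixed anhydride at the carboxyl group is hydrolysed in the aqueous work-up, which the aryl acetates should survive.

Step 2
Reactants: 2 3,4-diacetoxybenzoic acid
Product: 3 3,4-diacetoxybenzoyl chloride
Conditions: (COCl)2 (1.3 equiv), cat. DMF, CH2Cl2, 0 °C → rt; evaporate, use crude
Reagents that add atoms: oxalyl chloride, O=C(Cl)C(=O)Cl
Why: Acid chloride formation through the Vilsmeier-type chloroiminium species, under non-nucleophilic conditions that leave the aryl acetates alone and give only gaseous by-products.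

Step 3
Reactants: 4 1-(2,3,4-trimethoxyphenyl)ethanone; 3 3,4-diacetoxybenzoyl chloride
Product: 5 4-[3-oxo-3-(2,3,4-trimethoxyphenyl)propanoyl]-1,2-phenylene diacetate
Conditions: MgBr2·OEt2 (2.5 equiv), iPr2NEt (3 equiv), CH2Cl2, rt; 1 M HCl work-up
Reagents that add atoms: none
Why: Soft-enolisation C-acylation (crossed Claisen type): MgBr2 coordination acidifies the methyl ketone so that the amine can form the magnesium enolate, which is acylated on carbon by the acid chloride, a far better electrophile than the aryl acetates, and the product is held as a magnesium diketonate that should resist a second acylation.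

Step 4
Reactants: 5 4-[3-oxo-3-(2,3,4-trimethoxyphenyl)propanoyl]-1,2-phenylene diacetate
Product: 6 4-(5,6,7-trimethoxy-4-oxo-4H-chromen-2-yl)-1,2-phenylene diacetate
Conditions: graphite anode, Pt cathode, undivided cell, Bu4NBF4 (0.1 M), HFIP, constant current (about 5 mA cm−2, 2.2 F mol−1), rt
Reagents that add atoms: none
Why: Proposed new method: the anode should remove one electron from the most electron-rich part of 5, the trimethoxyaryl ring A conjugated through C4 with the chelated Z-enol, and in HFIP the radical cation should live long enough for the enol oxygen on C2 to add to C8a; a second electron and two protons are then lost (the protons leave as H2 at the cathode), which rearomatises ring A and completes the O1–C8a bond, and if the first electron is taken from the enol instead, the resulting oxygen-centred radical can add to the same carbon, so both paths converge. The closest known reaction types are the anodic dehydrogenative lactonisation of biaryl-2-carboxylic acids and hypervalent-iodine or copper-mediated oxidative C–O cyclisations onto electron-rich arenes; a 1,3-diketone enol has not been used as the oxygen partner in this way. Ring C closes in a six-membered mode, 6-endo-trig with respect to the C4a=C8a bond, from a planar hydrogen-bonded enol that already holds the oxygen next to C8a. No stereocentre is formed. Selectivity between the two aryl rings is needed and is secured by three methoxy donors on ring A against two acetoxy groups and the acyl group on ring B; within ring A, C8a is the only ortho carbon that carries hydrogen (the other, C5, bears OMe and could only give a non-aromatisable ipso adduct) and it lies para to the C6 methoxy group, which supports positive charge there. Over-oxidation should be limited because flavone 6 is a vinylogous ester that HFIP hydrogen-bonds at its basic carbonyl, and because the charge is kept close to 2 F per mole.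

Step 5
Reactants: 6 4-(5,6,7-trimethoxy-4-oxo-4H-chromen-2-yl)-1,2-phenylene diacetate
Product: 8 6-hydroxyluteolin, via 6-hydroxyluteolin 3',4'-diacetate 7 (not isolated)
Conditions: BBr3 (8 equiv), CH2Cl2, −78 °C → rt; then MeOH, 0 → 50 °C, argon
Reagents that add atoms: none
Why: BBr3 ether cleavage (Lewis adduct, then SN2 attack of bromide on methyl) should remove all three methyl groups, the C5 ether helped by chelation to the C4 carbonyl, and the HBr/MeOH formed in the quench transesterifies the two aryl acetates; the 5,6,7-trihydroxy pattern is the stable side of the Wessely–Moser equilibrium, so no isomerisation is expected.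

Step 6
Reactants: 8 6-hydroxyluteolin
Product: 9 2-(3,4-diacetoxyphenyl)-4-oxo-4H-chromene-5,6,7-triyl triacetate
Conditions: Ac2O (10 equiv), pyridine, cat. DMAP, rt, argon
Reagents that add atoms: acetic anhydride, CC(=O)OC(C)=O
Why: DMAP-catalysed peracetylation; the hydrogen-bonded 5-OH reacts last but should be acylated by excess anhydride, turning the air-sensitive pentaphenol into a stable pentaacetate.

Step 7
Reactants: 9 2-(3,4-diacetoxyphenyl)-4-oxo-4H-chromene-5,6,7-triyl triacetate
Product: 10 2-(3,4-diacetoxyphenyl)-7-hydroxy-4-oxo-4H-chromene-5,6-diyl diacetate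
Conditions: PhSH (1.2 equiv), imidazole (0.3 equiv), NMP, 0 °C → rt
Reagents that add atoms: none
Why: Thiolate transacylation removes the acetate of the most acidic phenol, which in flavone peracetates is 7-OH (C7 is para to C4a, which carries the C4 carbonyl); a small excess of thiol at low temperature should spare the next most activated 4'-acetate, and the 6-acetyl group has no thermodynamic reason to move onto the more acidic O7.

Step 8
Reactants: 10 2-(3,4-diacetoxyphenyl)-7-hydroxy-4-oxo-4H-chromene-5,6-diyl diacetate
Product: 11 pyridinium 5,6-diacetoxy-2-(3,4-diacetoxyphenyl)-4-oxo-4H-chromen-7-yl sulfate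
Conditions: SO3·pyridine (3 equiv), pyridine, rt; precipitate with Et2O
Reagents that add atoms: sulfur trioxide–pyridine complex, O=S(=O)([O-])[n+]1ccccc1
Why: O-Sulfation (sulfuryl transfer from the SO3–amine complex) of the single free phenol should give the sulfate monoester as its pyridinium salt, the other four oxygens being blocked as acetates.

Step 9
Reactants: 11 pyridinium 5,6-diacetoxy-2-(3,4-diacetoxyphenyl)-4-oxo-4H-chromen-7-yl sulfate
Product: 13 6-hydroxyluteolin 7-sulfate, via ammonium 6-hydroxyluteolin 7-sulfate 12 (not isolated)
Conditions: NH3 (7 M in MeOH, degassed), 0 °C → rt, argon; evaporate; then 1 M aq. HCl (1.0 equiv), 0 °C; Sephadex LH-20 (MeOH/H2O)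
Reagents that add atoms: none
Why: Ammonolysis cleaves the four aryl acetates while the aryl sulfate monoanion is inert to ammonia, and one equivalent of cold mineral acid followed by gel filtration should release the free hydrogen sulfate, whose S–O–aryl bond needs hot acid to hydrolyse.

**Compound list**

1 | 3,4-dihydroxybenzoic acid | O=C(O)c1ccc(O)c(O)c1 | starting material
2 | 3,4-diacetoxybenzoic acid | CC(=O)Oc1ccc(C(=O)O)cc1OC(C)=O | intermediate
3 | 3,4-diacetoxybenzoyl chloride | CC(=O)Oc1ccc(C(=O)Cl)cc1OC(C)=O | intermediate
4 | 1-(2,3,4-trimethoxyphenyl)ethanone | COc1ccc(C(C)=O)c(OC)c1OC | starting material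
5 | 4-[3-oxo-3-(2,3,4-trimethoxyphenyl)propanoyl]-1,2-phenylene diacetate | COc1ccc(C(=O)CC(=O)c2ccc(OC(C)=O)c(OC(C)=O)c2)c(OC)c1OC | intermediate
6 | 4-(5,6,7-trimethoxy-4-oxo-4H-chromen-2-yl)-1,2-phenylene diacetate | COc1cc2oc(-c3ccc(OC(C)=O)c(OC(C)=O)c3)cc(=O)c2c(OC)c1OC | intermediate
7 | 6-hydroxyluteolin 3',4'-diacetate, 4-(5,6,7-trihydroxy-4-oxo-4H-chromen-2-yl)-1,2-phenylene diacetate | CC(=O)Oc1ccc(-c2cc(=O)c3c(O)c(O)c(O)cc3o2)cc1OC(C)=O | intermediate
8 | 6-hydroxyluteolin, 2-(3,4-dihydroxyphenyl)-5,6,7-trihydroxy-4H-chromen-4-one | O=c1cc(-c2ccc(O)c(O)c2)oc2cc(O)c(O)c(O)c12 | intermediate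
9 | 2-(3,4-diacetoxyphenyl)-4-oxo-4H-chromene-5,6,7-triyl triacetate | CC(=O)Oc1ccc(-c2cc(=O)c3c(OC(C)=O)c(OC(C)=O)c(OC(C)=O)cc3o2)cc1OC(C)=O | intermediate
10 | 2-(3,4-diacetoxyphenyl)-7-hydroxy-4-oxo-4H-chromene-5,6-diyl diacetate | CC(=O)Oc1ccc(-c2cc(=O)c3c(OC(C)=O)c(OC(C)=O)c(O)cc3o2)cc1OC(C)=O | intermediate
11 | pyridinium 5,6-diacetoxy-2-(3,4-diacetoxyphenyl)-4-oxo-4H-chromen-7-yl sulfate | CC(=O)Oc1ccc(-c2cc(=O)c3c(OC(C)=O)c(OC(C)=O)c(OS(=O)(=O)[O-])cc3o2)cc1OC(C)=O.c1cc[nH+]cc1 | intermediate
12 | ammonium 2-(3,4-dihydroxyphenyl)-5,6-dihydroxy-4-oxo-4H-chromen-7-yl sulfate | [NH4+].O=c1cc(-c2ccc(O)c(O)c2)oc2cc(OS(=O)(=O)[O-])c(O)c(O)c12 | intermediate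
13 | 6-hydroxyluteolin 7-sulfate, 2-(3,4-dihydroxyphenyl)-5,6-dihydroxy-4-oxo-4H-chromen-7-yl hydrogen sulfate | O=c1cc(-c2ccc(O)c(O)c2)oc2cc(OS(=O)(=O)O)c(O)c(O)c12 | target

**Step count**

Total: 9 steps. Longest linear sequence: 9 steps (1 → 13); compound 4 enters at step 3 without prior steps.

**Steps most likely to fail**

1. Step 4 (anodic ring closure). Electron loss may take place at the diketone enol and lead to coupling at C3 (dimers, solvent adducts) faster than O–C8a bond formation. The C6 methoxy group is flanked on both sides and twisted, so it activates C8a less than a free para-methoxy group would. The enol oxygen may also attack the methoxy-bearing ortho carbon and dearomatise ring A, the flavone may be oxidised further, and alkoxide formed at the cathode may strip acetates. Fallback (known chemistry, Baker–Venkataraman route) sets out from acid chloride 3 and comes back at 6. Purchased 1-(6-hydroxy-2,3,4-trimethoxyphenyl)ethanone (COc1cc(O)c(C(C)=O)c(OC)c1OC) is O-acylated with 3 (pyridine, CH2Cl2, 0 °C) to 2-acetyl-3,4,5-trimethoxyphenyl 3,4-diacetoxybenzoate F1. LiN(SiMe3)2 (THF, −78 → −20 °C, AcOH quench) should bring about the 1,5-acyl shift to 4-[3-(6-hydroxy-2,3,4-trimethoxyphenyl)-3-oxopropanoyl]-1,2-phenylene diacetate F2. AcOH with cat. H2SO4 at 90 °C cyclodehydrates F2 to 6. Here O1 is carried in as a phenol, so no C–H oxidation is needed; any acetate lost on the way is of no consequence, since step 5 removes both.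

2. Step 7 (selective 7-O-deacetylation). Site selectivity of the transacylation may erode through competing cleavage of the 4'-acetate or through migration of the 6-acetyl group to O7 once the phenoxide is free. Fallback sets out from pentaacetate 9 and comes back at 10, using alkylative trapping in place of transacylation. Heating 9 with benzyl bromide, K2CO3 and KI in acetone should cleave only the 7-acetate and fix the phenoxide at once as 7-(benzyloxy)-2-(3,4-diacetoxyphenyl)-4-oxo-4H-chromene-5,6-diyl diacetate F3, leaving no ortho-acetoxy phenoxide to equilibrate. Hydrogenolysis (H2, Pd/C, EtOAc, rt) then uncovers 7-OH under neutral conditions and gives 10.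

3. Step 8 (sulfation). In the basic medium the 6-acetyl group may shift to O7 before sulfuryl transfer, so that sulfate is delivered to O6, or acetates may be lost and more than one sulfate introduced. Fallback sets out from 8 and comes back at 13, with no protecting groups. 6-Hydroxyluteolin 8 is treated with Bu4NHSO4 and dicyclohexylcarbodiimide in pyridine at 4 °C, conditions under which flavone hydroxyls react in the order 7 > 4' while the chelated 5-OH and catechol-type hydroxyls stay free. This should give tetrabutylammonium 6-hydroxyluteolin 7-sulfate F4. Methanolic KOAc converts F4 into the sparingly soluble potassium 6-hydroxyluteolin 7-sulfate F5. One equivalent of cold dilute HCl and Sephadex LH-20, as in step 9, then lead to 13.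

**Further compounds**

F1 | step 4 | 2-acetyl-3,4,5-trimethoxyphenyl 3,4-diacetoxybenzoate | COc1cc(OC(=O)c2ccc(OC(C)=O)c(OC(C)=O)c2)c(C(C)=O)c(OC)c1OC
F2 | step 4 | 4-[3-(6-hydroxy-2,3,4-trimethoxyphenyl)-3-oxopropanoyl]-1,2-phenylene diacetate | COc1cc(O)c(C(=O)CC(=O)c2ccc(OC(C)=O)c(OC(C)=O)c2)c(OC)c1OC
F3 | step 7 | 7-(benzyloxy)-2-(3,4-diacetoxyphenyl)-4-oxo-4H-chromene-5,6-diyl diacetate | CC(=O)Oc1ccc(-c2cc(=O)c3c(OC(C)=O)c(OC(C)=O)c(OCc4ccccc4)cc3o2)cc1OC(C)=O
F4 | step 8 | tetrabutylammonium 2-(3,4-dihydroxyphenyl)-5,6-dihydroxy-4-oxo-4H-chromen-7-yl sulfate | CCCC[N+](CCCC)(CCCC)CCCC.O=c1cc(-c2ccc(O)c(O)c2)oc2cc(OS(=O)(=O)[O-])c(O)c(O)c12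
F5 | step 8 | potassium 2-(3,4-dihydroxyphenyl)-5,6-dihydroxy-4-oxo-4H-chromen-7-yl sulfate | [K+].O=c1cc(-c2ccc(O)c(O)c2)oc2cc(OS(=O)(=O)[O-])c(O)c(O)c12
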